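The daucane skeleton (azulene numbering) is cut at C3–C3a and at C8–C8a, which leads back to an achiral bisabolane-type ketone. One acid-catalysed operation joins the C3 ketone to the exocyclic alkene carbon (C3a), closing the cyclopentanol ring, and then moves the allylic ring methylene C8 from the spiro centre to C8a, turning the cyclohexene into the cycloheptadiene and fixing C3 and C8a. The step exploits the vicinal pair C3a/C8a, shared by the five- and the seven-membered ring, with the tertiary carbinol C3 next to it. The precursor is (6Z)-2-methyl-6-(4-methylcyclohex-3-en-1-ylidene)heptan-3-one, built with defined alkene geometry.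

Key step: step 6

Remark on the precursor: the cascade requires the 6Z alkene (side chain cis to the allylic ring CH2). A 6E drawing of this ketone would put the homoallylic CH2 anti to the new bond and lead to the 3a,5-diene isomer. The Z isomer is therefore taken as the correct precursor, and its geometry is set by construction (steps 2 and 3), not by a rearrangement that cannot tell the two ring arms apart.

Remark on the catalyst: the sense of induction of the chiral acid in step 6 cannot be predicted; one calibration run settles which of its mirror-image forms is used.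

Step 1
Reactants: 1 prop-2-yn-1-ol; 2 4-bromo-2-methylbut-1-ene
Product: 4 6-methylhept-6-en-2-yn-1-ol, via dilithiated propargyl alcohol 3 (not isolated)
Conditions: LiNH2 (2.2 equiv), NH3(l), −33 °C; then 2, THF, −33 °C to rt; aq. NH4Cl
Reagents that add atoms: 2 4-bromo-2-methylbut-1-ene, C=C(C)CCBr
Why: alkylation of an alkynide (SN2): in the dianion the carbanion is far more nucleophilic than the alkoxide, so the primary bromide is attacked at carbon only and no stereocentre is formed.

Step 2
Reactants: 4 6-methylhept-6-en-2-yn-1-ol; 5 methylmagnesium bromide; 6 allyl bromide (3-bromoprop-1-ene)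
Product: 8 (2Z)-2,6-dimethyl-3-(prop-2-en-1-yl)hepta-2,6-dien-1-ol, via oxamagnesacycle 7 (not isolated)
Conditions: MeMgBr (3.5 equiv), CuI (15 mol%), Et2O, 0 °C to reflux; then allyl bromide (4 equiv), −20 °C to rt; aq. NH4Cl
Reagents that add atoms: 5 methylmagnesium bromide, C[Mg]Br; 6 allyl bromide, C=CCBr
Why: copper-catalysed anti-carbomagnesiation of a propargylic alcohol followed by allylation of the alkenylmagnesium with retention: the alkoxide directs methyl to the carbinol-bearing alkyne carbon and holds magnesium on the other carbon in a five-membered chelate, so the allyl group ends cis to CH2OH and the tetrasubstituted alkene should form as the Z isomer only.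

Step 3
Reactants: 8 (2Z)-2,6-dimethyl-3-(prop-2-en-1-yl)hepta-2,6-dien-1-ol
Product: 9 (2Z)-2-(4-methylcyclohex-3-en-1-ylidene)propan-1-ol
Conditions: second-generation Grubbs catalyst RuCl2(=CHPh)(PCy3)(H2IMes) (3 mol%), CH2Cl2 (0.01 M), 40 °C
Reagents that add atoms: none
Why: ring-closing metathesis joins the monosubstituted to the 1,1-disubstituted terminal alkene and closes the cyclohexene, while the tetrasubstituted alkene is inert to the catalyst, so its geometry is kept and the ring CH2 that came from the allyl group, now the allylic one, stays cis to CH2OH.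

Step 4
Reactants: 9 (2Z)-2-(4-methylcyclohex-3-en-1-ylidene)propan-1-ol
Product: 10 (Z)-4-(1-bromopropan-2-ylidene)-1-methylcyclohex-1-ene
Conditions: CBr4, PPh3, CH2Cl2, −20 °C to 0 °C; used at once
Reagents that add atoms: carbon tetrabromide, BrC(Br)(Br)Br
Why: Appel bromination (SN2 of bromide on the primary alkoxyphosphonium carbon) under neutral, cold conditions, so that the allylic bromide neither ionises nor loses its alkene geometry.

Step 5
Reactants: 10 (Z)-4-(1-bromopropan-2-ylidene)-1-methylcyclohex-1-ene; 11 3-methylbutan-2-one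
Product: 13 (6Z)-2-methyl-6-(4-methylcyclohex-3-en-1-ylidene)heptan-3-one, via lithium enolate 12 (not isolated)
Conditions: LiN(i-Pr)2 (2.5 equiv), 11 (2.6 equiv), THF, −78 °C; then 10, −78 °C to −20 °C
Reagents that add atoms: 11 3-methylbutan-2-one, CC(=O)C(C)C
Why: enolate alkylation: kinetic deprotonation occurs at the methyl group and the lithium enolate displaces the primary allylic bromide by SN2 at carbon, the excess of enolate suppressing proton transfer and double alkylation, and the alkene is not touched.

Step 6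
Reactants: 13 (6Z)-2-methyl-6-(4-methylcyclohex-3-en-1-ylidene)heptan-3-one
Product: 16 (3R,8aR)-6,8a-dimethyl-3-(propan-2-yl)-1,2,3,5,8,8a-hexahydroazulen-3-ol, via spirocyclic C8a cation 14 (not isolated), via ring-expanded C3a cation 15 (not isolated)
Conditions: IDPi acid HN[P(=NSO2CF3)(O2C20H10Ar2)]2 (Ar = 3,5-(CF3)2C6H3; C74H33F30N3O8P2S2; 5 mol%; its enantiomer chosen for the (3R,8aR)-alcohol 16), CH2Cl2, −60 °C to −20 °C; then Et3N
Reagents that add atoms: none
Why: Proposed new method: the confined acid protonates the ketone within its chiral pocket, the ring carbon of the tetrasubstituted alkene (C3a) adds to C3 in a Prins closure of the cyclopentanol ring (5-endo-trig at the alkene, 5-exo-trig at the carbonyl) to give the C8a cation 14, the allylic methylene C8 then moves from the spiro carbon to C8a in a 1,2-shift that enlarges the six-membered ring to the seven-membered one (ring expansion, not a ring closure) to give 15, and the counter-anion removes a C4 proton, the only β-proton of that cation. The closest known reaction types are acid-promoted intramolecular Prins and carbonyl-ene cyclisations of unsaturated carbonyl compounds and confined-acid-catalysed Wagner–Meerwein shifts of alkenyl cycloalkanes; their combination on a dialkyl ketone and its enantioselective course are untested. C3 is controlled by the catalyst, which selects the ketone face, and its hydroxyl ends on the side of the C8a methyl because the hydrogen-bonded anion stays close to the developing C8a cation while the isopropyl group turns away from that methyl. C8a is controlled, relative to C3, by the Z alkene: the forming five-membered ring twists the spiro centre so that only the ring methylene cis to the side chain, the allylic one, lies parallel to the empty orbital, and it migrates suprafacially to the face of C8a opposite the new C3–C3a bond. The step needs face selection at the ketone, migration of the allylic and not the homoallylic methylene, and proton loss that outruns both early deprotonation of 14 and a pinacol-type shift of isopropyl to C3a; the first rests on the catalyst, the second on the alkene geometry fixed in steps 2 and 3, the third on the weakly basic anion, which lets the cation rearrange and then sits next to C4.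

Step 7
Reactants: 16 (3R,8aR)-6,8a-dimethyl-3-(propan-2-yl)-1,2,3,5,8,8a-hexahydroazulen-3-ol
Product: 17 (3R,6R,7S,8aR)-6,7-epoxy-6,8a-dimethyl-3-(propan-2-yl)-1,2,3,5,6,7,8,8a-octahydroazulen-3-ol (6α,7α-epoxide)
Conditions: 1,2:4,5-di-O-isopropylidene-β-L-erythro-2,3-hexodiulo-2,6-pyranose (30 mol%), KHSO5 (as Oxone, 2KHSO5·KHSO4·K2SO4), K2CO3, Bu4NHSO4, MeCN/CH2(OMe)2/aq. buffer (pH 10.5), 0 °C
Reagents that add atoms: potassium peroxymonosulfate KHSO5, [K+].[O-]S(=O)(=O)OO
Why: Shi epoxidation (chiral dioxirane, spiro transition state): the bulky dioxirane should react at the open C6=C7 bond and not at C3a=C4, which lies between two fully substituted carbons, and the L-fructose-derived ketone delivers oxygen to the α face, which is also the face away from the angular methyl, so reagent and substrate control agree and the 6,7-epoxide is set as α.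

Step 8
Reactants: 17 (3R,6R,7S,8aR)-6,7-epoxy-6,8a-dimethyl-3-(propan-2-yl)-1,2,3,5,6,7,8,8a-octahydroazulen-3-ol
Product: 19 (3R,3aS,4S,6R,7S,8aR)-6,7-epoxy-6,8a-dimethyl-3-(propan-2-yl)decahydroazulene-3,4-diol, via C4 alkylborane 18 (not isolated)
Conditions: BH3·SMe2 (3 equiv), THF, 0 °C to rt; then NaOH, H2O2, 0 °C
Reagents that add atoms: hydrogen peroxide, OO
Why: hydroboration–oxidation (syn addition with boron at the less substituted C4, then C–B to C–O with retention): borane should approach the α face, away from the angular methyl on C8a and from the borylated C3 oxygen, so that the C3a hydrogen and the C4 hydroxyl are both α and the ring fusion is trans, while the epoxide and the tertiary alcohol are expected to survive the cold borane and the alkaline peroxide.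

Step 9
Reactants: 19 (3R,3aS,4S,6R,7S,8aR)-6,7-epoxy-6,8a-dimethyl-3-(propan-2-yl)decahydroazulene-3,4-diol; 20 4-(benzyloxy)benzoyl chloride
Product: 21 (3R,3aS,4S,6R,7S,8aR)-6,7-epoxy-3-hydroxy-6,8a-dimethyl-3-(propan-2-yl)decahydroazulen-4-yl 4-(benzyloxy)benzoate
Conditions: 20 (2 equiv), Et3N, DMAP (1 equiv), CH2Cl2, 0 °C to 40 °C
Reagents that add atoms: 20 4-(benzyloxy)benzoyl chloride, O=C(Cl)c1ccc(OCc2ccccc2)cc1
Why: DMAP-catalysed acylation (nucleophilic catalysis) of the only secondary alcohol, the tertiary C3 hydroxyl being too hindered to react and the basic medium leaving the epoxide intact, with no stereocentre touched.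

Step 10
Reactants: 21 (3R,3aS,4S,6R,7S,8aR)-6,7-epoxy-3-hydroxy-6,8a-dimethyl-3-(propan-2-yl)decahydroazulen-4-yl 4-(benzyloxy)benzoate
Product: 22 (3R,3aS,4S,6S,7S,8aR)-3,6,7-trihydroxy-6,8a-dimethyl-3-(propan-2-yl)decahydroazulen-4-yl 4-(benzyloxy)benzoate
Conditions: HClO4 (cat., 0.1 M aq.), THF/H2O, 0 °C
Reagents that add atoms: water, O
Why: acid-catalysed epoxide hydrolysis: water attacks the tertiary C6 from the β face with inversion while the C7–O bond stays, which gives the trans-diol with 6β-OH and 7α-OH, and the ester on the α face cannot reach the β side of C6 and so should not take part.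

Step 11
Reactants: 22 (3R,3aS,4S,6S,7S,8aR)-3,6,7-trihydroxy-6,8a-dimethyl-3-(propan-2-yl)decahydroazulen-4-yl 4-(benzyloxy)benzoate
Product: 23 (3R,3aS,4S,6S,7S,8aR)-3,6,7-trihydroxy-6,8a-dimethyl-3-(propan-2-yl)decahydroazulen-4-yl 4-hydroxybenzoate (CNP0197754.1)
Conditions: H2 (1 atm), Pd on carbon (10% Pd), EtOAc/EtOH, rt
Reagents that add atoms: none
Why: hydrogenolysis of the benzyl aryl ether over palladium on carbon, at a stage where no alkene or other reducible group is left and esters and alcohols are inert.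

Compound list
1 | prop-2-yn-1-ol | C#CCO | starting material
2 | 4-bromo-2-methylbut-1-ene | C=C(C)CCBr | starting material
3 | dilithiated prop-2-yn-1-ol (lithium alkynide and lithium alkoxide) | [Li]C#CCO[Li] | intermediate
4 | 6-methylhept-6-en-2-yn-1-ol | OCC#CCCC(C)=C | intermediate
5 | methylmagnesium bromide | C[Mg]Br | starting material
6 | allyl bromide (3-bromoprop-1-ene) | C=CCBr | starting material
7 | 4-methyl-3-(3-methylbut-3-en-1-yl)-2,5-dihydro-1,2-oxamagnesole (chelated alkenylmagnesium alkoxide, magnesium cis to the CH2O carbon) | CC1=C(CCC(C)=C)[Mg]OC1 | intermediate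
8 | (2Z)-2,6-dimethyl-3-(prop-2-en-1-yl)hepta-2,6-dien-1-ol | OC/C(C)=C(\CC=C)CCC(C)=C | intermediate
9 | (2Z)-2-(4-methylcyclohex-3-en-1-ylidene)propan-1-ol | OC/C(C)=C1\CC=C(C)CC1 | intermediate
10 | (Z)-4-(1-bromopropan-2-ylidene)-1-methylcyclohex-1-ene | BrC/C(C)=C1\CC=C(C)CC1 | intermediate
11 | 3-methylbutan-2-one | CC(=O)C(C)C | starting material
12 | lithium 3-methylbut-1-en-2-olate | [Li]OC(=C)C(C)C | intermediate
13 | (6Z)-2-methyl-6-(4-methylcyclohex-3-en-1-ylidene)heptan-3-one | CC(C)C(=O)CC/C(C)=C1\CC=C(C)CC1 | intermediate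
14 | 1-hydroxy-4,8-dimethyl-1-(propan-2-yl)spiro[4.5]dec-7-en-4-ylium (carbinol carbon as in 16; hydroxyl cis to the homoallylic ring CH2, isopropyl cis to the allylic ring CH2) | CC(C)[C@]1(O)CC[C+](C)[C@]12CC=C(C)CC2 | intermediate
15 | 3-hydroxy-6,8a-dimethyl-3-(propan-2-yl)-1,2,3,4,5,8-hexahydro-8aH-azulen-3a-ylium (C3 and C8a as in 16) | CC(C)[C@]1(O)CC[C@]2(C)CC=C(C)CC[C+]12 | intermediate
16 | (3R,8aR)-6,8a-dimethyl-3-(propan-2-yl)-1,2,3,5,8,8a-hexahydroazulen-3-ol | CC(C)[C@]1(O)CC[C@]2(C)CC=C(C)CC=C21 | intermediate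
17 | (3R,6R,7S,8aR)-6,7-epoxy-6,8a-dimethyl-3-(propan-2-yl)-1,2,3,5,6,7,8,8a-octahydroazulen-3-ol | CC(C)[C@]1(O)CC[C@]2(C)C[C@@H]3O[C@]3(C)CC=C21 | intermediate
18 | 4α-boryl-3-O-boryl adduct of 17 (BH2 on C4, OBH2 on C3, 3a-H α, trans ring fusion) | CC(C)[C@]1(OB)CC[C@]2(C)C[C@@H]3O[C@]3(C)C[C@H](B)[C@H]21 | intermediate
19 | (3R,3aS,4S,6R,7S,8aR)-6,7-epoxy-6,8a-dimethyl-3-(propan-2-yl)decahydroazulene-3,4-diol | CC(C)[C@]1(O)CC[C@]2(C)C[C@@H]3O[C@]3(C)C[C@H](O)[C@H]21 | intermediate
20 | 4-(benzyloxy)benzoyl chloride | O=C(Cl)c1ccc(OCc2ccccc2)cc1 | starting material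
21 | (3R,3aS,4S,6R,7S,8aR)-6,7-epoxy-3-hydroxy-6,8a-dimethyl-3-(propan-2-yl)decahydroazulen-4-yl 4-(benzyloxy)benzoate | CC(C)[C@]1(O)CC[C@]2(C)C[C@@H]3O[C@]3(C)C[C@H](OC(=O)c4ccc(OCc5ccccc5)cc4)[C@H]21 | intermediate
22 | (3R,3aS,4S,6S,7S,8aR)-3,6,7-trihydroxy-6,8a-dimethyl-3-(propan-2-yl)decahydroazulen-4-yl 4-(benzyloxy)benzoate | CC(C)[C@]1(O)CC[C@]2(C)C[C@H](O)[C@@](C)(O)C[C@H](OC(=O)c3ccc(OCc4ccccc4)cc3)[C@H]21 | intermediate
23 | (3R,3aS,4S,6S,7S,8aR)-3,6,7-trihydroxy-6,8a-dimethyl-3-(propan-2-yl)decahydroazulen-4-yl 4-hydroxybenzoate | CC(C)[C@]1(O)CC[C@]2(C)C[C@H](O)[C@@](C)(O)C[C@H](OC(=O)c3ccc(O)cc3)[C@H]21 | target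

Total step count: 11
Longest linear sequence: 11 steps (1 to 23); 2, 5, 6, 11 and 20 are bought.

Steps most likely to fail

1. Step 6 (Proposed new method).
What may go wrong:
- the C8a cation may lose a methyl or ring proton before the shift;
- the homoallylic instead of the allylic methylene may migrate;
- the C3a cation may undergo a pinacol-type shift of the isopropyl group instead of losing the C4 proton;
- the acid may protonate an alkene instead of the ketone;
- the pocket may discriminate the two ketone faces poorly.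

Fallback, with known reactions only; it sets out from allyl bromide 6, uses bromide 2 again, and comes back to the route at 16. Propanenitrile is deprotonated with LiN(i-Pr)2 (THF, −78 °C) and alkylated with 6 to racemic 2-methylpent-4-enenitrile F1. A second deprotonation and alkylation with 2-(2-bromoethyl)-1,3-dioxolane creates the quaternary carbon, the later C8a, of 2-[2-(1,3-dioxolan-2-yl)ethyl]-2-methylpent-4-enenitrile F2. (3-Methylbut-3-en-1-yl)lithium, made from 2 and t-BuLi, adds to the nitrile, and buffered aqueous acetic acid hydrolyses the imine to 6-[2-(1,3-dioxolan-2-yl)ethyl]-2,6-dimethylnona-1,8-dien-5-one F3. Ring-closing metathesis (second-generation Grubbs catalyst RuCl2(=CHPh)(PCy3)(H2IMes), CH2Cl2, 40 °C) closes the seven-membered ring of 2-[2-(1,3-dioxolan-2-yl)ethyl]-2,5-dimethylcyclohept-4-en-1-one F4. KN(SiMe3)2 and PhNTf2 (THF, −78 °C) give the only possible enol triflate, 7-[2-(1,3-dioxolan-2-yl)ethyl]-4,7-dimethylcyclohepta-1,4-dien-1-yl trifluoromethanesulfonate F5. Aqueous HCl in THF frees the aldehyde 4,7-dimethyl-7-(3-oxopropyl)cyclohepta-1,4-dien-1-yl trifluoromethanesulfonate F6. An intramolecular Nozaki–Hiyama–Kishi reaction (CrCl2, NiCl2 cat., DMF) joins C3a to C3 and gives 6,8a-dimethyl-1,2,3,5,8,8a-hexahydroazulen-3-ol F7, which Dess–Martin periodinane oxidises to 6,8a-dimethyl-1,2,8,8a-tetrahydroazulen-3(5H)-one F8. Isopropylmagnesium chloride with CeCl3 (THF, −78 °C) should add to the ketone from the face opposite the angular methyl and give, with the hydroxyl cis to that methyl, racemic 6,8a-dimethyl-3-(propan-2-yl)-1,2,3,5,8,8a-hexahydroazulen-3-ol F9. Preparative chromatography on a chiral stationary phase then separates the enantiomers and delivers 16.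

2. Step 8.
What may go wrong: reductive opening of the epoxide by borane may compete with the slow hydroboration of the hindered C3a=C4 bond, and boron may also be delivered to the β face.

Fallback; it sets out from epoxide 17 and comes back at 22. The epoxide is hydrolysed first (HClO4 cat., THF/H2O, 0 °C) to (3R,6S,7S,8aR)-6,8a-dimethyl-3-(propan-2-yl)-1,2,3,5,6,7,8,8a-octahydroazulene-3,6,7-triol F10. 2,2-Dimethoxypropane and pyridinium p-toluenesulfonate convert the trans-diol into the 6,7-O-isopropylidene acetal of that triol F11. Hydroboration–oxidation (BH3·SMe2, then NaOH/H2O2), now without an epoxide in the molecule, should give the 4α-alcohol, the 6,7-O-isopropylidene acetal of (3R,3aS,4S,6S,7S,8aR)-6,8a-dimethyl-3-(propan-2-yl)decahydroazulene-3,4,6,7-tetrol F12. Acylation with 20 (Et3N, DMAP) gives its 4-O-[4-(benzyloxy)benzoyl] derivative F13, and aqueous acetic acid removes the acetal to give 22.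

3. Step 2.
What may go wrong: methylmagnesiation of the internal alkyne may be slow or may place methyl on either alkyne carbon, and the alkenylmagnesium may be protonated before it is allylated.

Fallback; it sets out from allyl bromide 6, now brought in as allylzinc bromide, and comes back at 8. The dianion of ethyl 2-methylacetoacetate (NaH, then n-BuLi, THF) is alkylated at its terminal carbon with 3-chloro-2-methylprop-1-ene to give ethyl 2,6-dimethyl-3-oxohept-6-enoate F14. Enol triflation through the chelated lithium enolate (aq. LiOH, Tf2O, toluene) gives the Z enol triflate, ethyl (2Z)-2,6-dimethyl-3-{[(trifluoromethyl)sulfonyl]oxy}hepta-2,6-dienoate F15. Negishi coupling with allylzinc bromide, made from 6 and zinc (Pd(PPh3)4, THF), replaces the triflate with retention and gives ethyl (2Z)-2,6-dimethyl-3-(prop-2-en-1-yl)hepta-2,6-dienoate F16. Reduction with i-Bu2AlH (CH2Cl2, −78 °C) gives 8.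

Further compounds
F1 | step 6 | 2-methylpent-4-enenitrile (racemic) | C=CCC(C)C#N
F2 | step 6 | 2-[2-(1,3-dioxolan-2-yl)ethyl]-2-methylpent-4-enenitrile (racemic) | C=CCC(C)(CCC1OCCO1)C#N
F3 | step 6 | 6-[2-(1,3-dioxolan-2-yl)ethyl]-2,6-dimethylnona-1,8-dien-5-one (racemic) | C=C(C)CCC(=O)C(C)(CC=C)CCC1OCCO1
F4 | step 6 | 2-[2-(1,3-dioxolan-2-yl)ethyl]-2,5-dimethylcyclohept-4-en-1-one (racemic) | O=C1CCC(C)=CCC1(C)CCC2OCCO2
F5 | step 6 | 7-[2-(1,3-dioxolan-2-yl)ethyl]-4,7-dimethylcyclohepta-1,4-dien-1-yl trifluoromethanesulfonate (racemic) | FC(F)(F)S(=O)(=O)OC1=CCC(C)=CCC1(C)CCC2OCCO2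
F6 | step 6 | 4,7-dimethyl-7-(3-oxopropyl)cyclohepta-1,4-dien-1-yl trifluoromethanesulfonate (racemic) | O=CCCC1(C)CC=C(C)CC=C1OS(=O)(=O)C(F)(F)F
F7 | step 6 | 6,8a-dimethyl-1,2,3,5,8,8a-hexahydroazulen-3-ol (racemic, both C3 epimers) | OC1CCC2(C)CC=C(C)CC=C12
F8 | step 6 | 6,8a-dimethyl-1,2,8,8a-tetrahydroazulen-3(5H)-one (racemic) | O=C1CCC2(C)CC=C(C)CC=C12
F9 | step 6 | racemic 6,8a-dimethyl-3-(propan-2-yl)-1,2,3,5,8,8a-hexahydroazulen-3-ol (3R,8aR and 3S,8aS) | CC(C)[C@]1(O)CC[C@]2(C)CC=C(C)CC=C21.CC(C)[C@@]1(O)CC[C@@]2(C)CC=C(C)CC=C21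
F10 | step 8 | (3R,6S,7S,8aR)-6,8a-dimethyl-3-(propan-2-yl)-1,2,3,5,6,7,8,8a-octahydroazulene-3,6,7-triol | CC(C)[C@]1(O)CC[C@]2(C)C[C@H](O)[C@@](C)(O)CC=C21
F11 | step 8 | 6,7-O-isopropylidene acetal of F10 | CC(C)[C@]1(O)CC[C@]2(C)C[C@@H]3OC(C)(C)O[C@@]3(C)CC=C21
F12 | step 8 | 6,7-O-isopropylidene acetal of (3R,3aS,4S,6S,7S,8aR)-6,8a-dimethyl-3-(propan-2-yl)decahydroazulene-3,4,6,7-tetrol | CC(C)[C@]1(O)CC[C@]2(C)C[C@@H]3OC(C)(C)O[C@@]3(C)C[C@H](O)[C@H]21
F13 | step 8 | 4-O-[4-(benzyloxy)benzoyl] derivative of F12 | CC(C)[C@]1(O)CC[C@]2(C)C[C@@H]3OC(C)(C)O[C@@]3(C)C[C@H](OC(=O)c4ccc(OCc5ccccc5)cc4)[C@H]21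
F14 | step 2 | ethyl 2,6-dimethyl-3-oxohept-6-enoate | CCOC(=O)C(C)C(=O)CCC(C)=C
F15 | step 2 | ethyl (2Z)-2,6-dimethyl-3-{[(trifluoromethyl)sulfonyl]oxy}hepta-2,6-dienoate | CCOC(=O)/C(C)=C(\OS(=O)(=O)C(F)(F)F)CCC(C)=C
F16 | step 2 | ethyl (2Z)-2,6-dimethyl-3-(prop-2-en-1-yl)hepta-2,6-dienoate | CCOC(=O)/C(C)=C(\CC=C)CCC(C)=C
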